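**Plan**
- Retrosynthesis: one trione ring is cut at both C(=O)–CMe2 bonds ([3+3]). This leaves 2,4-dimethylpentan-3-one and a malonyl unit, one carbonyl of which is tied as an enol δ-lactone to the other ring. Then the lactone C–O bond, the malonate–CH bond (Michael) and the CH=C bond (Knoevenagel) are cut, and last the first ring goes back to a phloroglucinol arene (four C–Me bonds, acetyl blocking group).
- Forward: ring 1 arises by dearomative tetramethylation of 2',4',6'-trihydroxyacetophenone and deacetylation. Isovaleraldehyde and dimethyl malonate are joined to it, and the temporary dihydropyranone ring is closed. Ring 2 is then built around the malonyl carbon in one flask, which also opens the temporary ring.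
- Enabling feature: C-3 of the dihydropyranone ring carries an acidic H between the enol-ester carbonyl C-2 and the ester carbonyl, and O-1 is the enolate oxygen of ring 1. A base therefore turns C-2 into a ketene, and the ketone offers its two tertiary α-CH carbons as a 1,3-dinucleophile.
- Stereochemistry (remark on the chemistry): the target SMILES holds no stereocentre, since the CH carbon bears two identical rings. The target is therefore one achiral compound and nothing has to be set. Intermediates 6, 9, 10, 12 and 13 are racemic, and their stereocentres are erased in the last step.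

Key step: step 6

**Step 1**
Reactants: 1 2',4',6'-trihydroxyacetophenone; 2 iodomethane
Product: 3 2-acetyl-3-hydroxy-4,4,6,6-tetramethylcyclohex-2-ene-1,5-dione
Conditions: NaOMe (6 equiv), MeI (6 equiv), MeOH, 0 °C → reflux; then aq. HCl
Reagents that add atoms: iodomethane (2), CI
Why: Dearomative C-alkylation of a phloroglucinol: the phenoxide is methylated twice at each free ring carbon, while the acetyl group blocks the third carbon and keeps the product as a stabilised β-triketone enolate, so that O-methylation should stay minor; no stereocentre.

**Step 2**
Reactants: 3 2-acetyl-3-hydroxy-4,4,6,6-tetramethylcyclohex-2-ene-1,5-dione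
Product: 4 syncarpic acid (5-hydroxy-2,2,6,6-tetramethylcyclohex-4-ene-1,3-dione)
Conditions: 6 M aq. HCl, reflux
Reagents that add atoms: none
Why: Acid-catalysed retro-Claisen deacylation of a 2-acyl-1,3-dione: water adds to the exocyclic acetyl carbonyl and C–C cleavage releases acetic acid, the ring carbonyls being shielded by the quaternary carbons.

**Step 3**
Reactants: 4 syncarpic acid; 5 3-methylbutanal
Product: 7 2,2,4,4-tetramethyl-6-(3-methylbutylidene)cyclohexane-1,3,5-trione, via piperidine Mannich base 6 (not isolated)
Conditions: piperidine (1.1 equiv), CH2Cl2, rt; then 1 M aq. HCl, rt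
Reagents that add atoms: none
Why: Knoevenagel condensation run through the Mannich base: stoichiometric piperidine traps the adduct as 6 and so keeps the reactive enone from taking up a second molecule of 4, and acid then eliminates the amine to the alkylidene triketone.

**Step 4**
Reactants: 7 2,2,4,4-tetramethyl-6-(3-methylbutylidene)cyclohexane-1,3,5-trione; 8 dimethyl malonate
Product: 9 dimethyl 2-[1-(2-hydroxy-3,3,5,5-tetramethyl-4,6-dioxocyclohex-1-en-1-yl)-3-methylbutyl]propanedioate (racemic)
Conditions: NaH (1.1 equiv), THF, 0 °C → rt; then 1 M aq. HCl
Reagents that add atoms: none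
Why: Michael addition of the malonate anion to the doubly activated alkylidene triketone should be irreversible because the adduct forms as the stable triketone enolate; the new stereocentre is racemic and without consequence.

**Step 5**
Reactants: 9 dimethyl 2-[1-(2-hydroxy-3,3,5,5-tetramethyl-4,6-dioxocyclohex-1-en-1-yl)-3-methylbutyl]propanedioate
Product: 10 methyl 6,6,8,8-tetramethyl-4-(2-methylpropyl)-2,5,7-trioxo-3,4,5,6,7,8-hexahydro-2H-chromene-3-carboxylate (racemic cis/trans mixture)
Conditions: p-TsOH·H2O (10 mol %), toluene, reflux, MeOH removed (4 Å MS in a Soxhlet)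
Reagents that add atoms: none
Why: Acid-catalysed enol lactonisation (intramolecular transesterification, 6-exo-trig), in which the enol OH of ring 1 closes a six-membered enol δ-lactone on one ester and removal of methanol drives it, as known for adducts of cyclic 1,3-diones with alkylidene malonates.

**Step 6**
Reactants: 10 methyl 6,6,8,8-tetramethyl-4-(2-methylpropyl)-2,5,7-trioxo-3,4,5,6,7,8-hexahydro-2H-chromene-3-carboxylate; 11 2,4-dimethylpentan-3-one
Product: 14 Watsonianone A, via methoxycarbonyl ketene 12 (not isolated), via acyclic triketo ester 13 (not isolated)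
Conditions: 11 (3.5 equiv), LDA (3.4 equiv), THF, −78 → 0 °C; then 10, −78 °C → rt, then 45 °C; 1 M aq. HCl
Reagents that add atoms: none
Why: Proposed new method: the enolate of 11 (the only strong base present) removes H-3 of 10, and the lactone enolate opens by E1cB loss of O-1, the enolate of ring 1 being a leaving group of carboxylate quality, to ketene 12, which a second enolate of 11 attacks with its tertiary carbon at the sp carbon (first CO–CMe2 bond, giving 13 as its dilithium salt). A third equivalent of enolate removes the one α-H left on the ketone of 13, and the new tertiary enolate attacks the methyl ester in a 6-(enolexo)-exo-trig Dieckmann closure that expels LiOMe, forms the second CO–CMe2 bond and leaves the new ring as its stabilised triketone enolate. The closest known reaction types are the [3+3] Claisen–Dieckmann condensation of acetonedicarboxylates with malonates to phloroglucinol esters, the cyclocondensation of activated aryl malonates with 1,3-dinucleophiles through ketenes and the Dieckmann closure of syncarpic-type triones; untested is the one-flask use of an unactivated ketone whose two α-carbons are tertiary. No stereocentre is formed: C-3 of 10 becomes sp2 and C-4 ends with two identical rings. The step needs C- and not O-acylation twice, which the lithium counter-ion in THF, the ketene as first electrophile, the reversibility of O-attack on a methyl ester and the triketone enolate as thermodynamic sink should secure; it also needs the acidic H-3 not to deactivate the malonyl unit, which the enol-lactone ring secures by turning that deprotonation into the ketene-forming event.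

**Compound list**
1 | 2',4',6'-trihydroxyacetophenone | CC(=O)c1c(O)cc(O)cc1O | starting material
2 | iodomethane | CI | starting material
3 | 2-acetyl-3-hydroxy-4,4,6,6-tetramethylcyclohex-2-ene-1,5-dione | CC(=O)C1=C(O)C(C)(C)C(=O)C(C)(C)C1=O | intermediate
4 | syncarpic acid (5-hydroxy-2,2,6,6-tetramethylcyclohex-4-ene-1,3-dione) | O=C1C=C(O)C(C)(C)C(=O)C1(C)C | intermediate
5 | 3-methylbutanal (isovaleraldehyde) | CC(C)CC=O | starting material
6 | 3-hydroxy-4,4,6,6-tetramethyl-2-[3-methyl-1-(piperidin-1-yl)butyl]cyclohex-2-ene-1,5-dione (piperidine Mannich base, racemic, drawn neutral) | CC(C)CC(N1CCCCC1)C1=C(O)C(C)(C)C(=O)C(C)(C)C1=O | intermediate (not isolated)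
7 | 2,2,4,4-tetramethyl-6-(3-methylbutylidene)cyclohexane-1,3,5-trione | CC(C)CC=C1C(=O)C(C)(C)C(=O)C(C)(C)C1=O | intermediate
8 | dimethyl malonate | COC(=O)CC(=O)OC | starting material
9 | dimethyl 2-[1-(2-hydroxy-3,3,5,5-tetramethyl-4,6-dioxocyclohex-1-en-1-yl)-3-methylbutyl]propanedioate (racemic) | COC(=O)C(C(=O)OC)C(CC(C)C)C1=C(O)C(C)(C)C(=O)C(C)(C)C1=O | intermediate
10 | methyl 6,6,8,8-tetramethyl-4-(2-methylpropyl)-2,5,7-trioxo-3,4,5,6,7,8-hexahydro-2H-chromene-3-carboxylate (racemic, cis/trans mixture) | COC(=O)C1C(CC(C)C)C2=C(OC1=O)C(C)(C)C(=O)C(C)(C)C2=O | intermediate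
11 | 2,4-dimethylpentan-3-one (diisopropyl ketone) | CC(C)C(=O)C(C)C | starting material
12 | methyl 2-[1-(2-hydroxy-3,3,5,5-tetramethyl-4,6-dioxocyclohex-1-en-1-yl)-3-methylbutyl]-3-oxoprop-2-enoate (methoxycarbonyl ketene, racemic, drawn neutral; present as lithium enolate of ring 1) | COC(=O)C(=C=O)C(CC(C)C)C1=C(O)C(C)(C)C(=O)C(C)(C)C1=O | intermediate (not isolated)
13 | methyl 2-[1-(2-hydroxy-3,3,5,5-tetramethyl-4,6-dioxocyclohex-1-en-1-yl)-3-methylbutyl]-4,4,6-trimethyl-3,5-dioxoheptanoate (diastereomer mixture, drawn neutral; present as lithium salt) | COC(=O)C(C(=O)C(C)(C)C(=O)C(C)C)C(CC(C)C)C1=C(O)C(C)(C)C(=O)C(C)(C)C1=O | intermediate (not isolated)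
14 | Watsonianone A (2,2'-(3-methylbutane-1,1-diyl)bis(3-hydroxy-4,4,6,6-tetramethylcyclohex-2-ene-1,5-dione), achiral) | CC(C)CC(C1=C(O)C(C)(C)C(=O)C(C)(C)C1=O)C1=C(O)C(C)(C)C(=O)C(C)(C)C1=O | target

**Totals**
Total step count: 6. Longest linear sequence: 6 steps (1 → 3 → 4 → 7 → 9 → 10 → 14).

**Steps most likely to fail**

Step 6 (Proposed new method). What may go wrong: O-acylation of the hindered tetrasubstituted enolate at either stage, proton transfer that quenches the enolate before C–C bond formation, or retro-Claisen cleavage of the non-enolisable 1,3-diketone of 13 by the liberated methoxide. Fallback with known chemistry: it sets out from 7 and 4 and comes back to the route at 14. The sodium enolate of 4 (NaH, THF, 0 °C → rt, then aq. HCl) is added to the alkylidene triketone 7 in a Michael addition. This is the usual Knoevenagel–Michael bis-adduct formation of cyclic 1,3-diones with aldehydes, and it gives 14 directly. The fallback makes no new compound (F0).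

Step 5. What may go wrong: retro-Michael loss of the malonate, or a ring closure that stalls, under acid and heat. Fallback: it sets out from 7 and comes back at 10. Commercial tert-butyl methyl malonate is added to 7 as its sodium salt (NaH, THF, 0 °C). This should give tert-butyl methyl 2-[1-(2-hydroxy-3,3,5,5-tetramethyl-4,6-dioxocyclohex-1-en-1-yl)-3-methylbutyl]propanedioate F1. TFA in CH2Cl2 at rt cleaves the tert-butyl ester to 2-[1-(2-hydroxy-3,3,5,5-tetramethyl-4,6-dioxocyclohex-1-en-1-yl)-3-methylbutyl]-3-methoxy-3-oxopropanoic acid F2. DCC with catalytic DMAP in CH2Cl2 at 0 °C then closes the enol lactone 10 by carbodiimide dehydration at low temperature, where neither retro-Michael reaction nor decarboxylation should compete.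

Step 4. What may go wrong: the malonate anion deprotonates the γ-CH2 of 7 (deconjugation to the dienolate), or adventitious alkoxide cleaves the triketone ring, instead of conjugate addition. Fallback: it sets out from 5, 8 and 4 and comes back at 9, with the roles of donor and acceptor reversed. Knoevenagel condensation of 5 with 8 (di-n-propylamine/AcOH cat., cyclohexane, reflux, Dean–Stark) should give dimethyl 2-(3-methylbutylidene)propanedioate F3. Syncarpic acid 4 is then added to F3 as the Michael donor (DBU cat., MeCN, 50 °C), which should give 9.

**Further compounds**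
F0 | step 6 | none | none
F1 | step 5 | tert-butyl methyl 2-[1-(2-hydroxy-3,3,5,5-tetramethyl-4,6-dioxocyclohex-1-en-1-yl)-3-methylbutyl]propanedioate (diastereomer mixture) | COC(=O)C(C(=O)OC(C)(C)C)C(CC(C)C)C1=C(O)C(C)(C)C(=O)C(C)(C)C1=O
F2 | step 5 | 2-[1-(2-hydroxy-3,3,5,5-tetramethyl-4,6-dioxocyclohex-1-en-1-yl)-3-methylbutyl]-3-methoxy-3-oxopropanoic acid (diastereomer mixture) | COC(=O)C(C(=O)O)C(CC(C)C)C1=C(O)C(C)(C)C(=O)C(C)(C)C1=O
F3 | step 4 | dimethyl 2-(3-methylbutylidene)propanedioate | CC(C)CC=C(C(=O)OC)C(=O)OC
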